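**Retrosynthetic overview**

1. Avoided: the usual Sonogashira/cycloisomerisation assembly of the 2‑arylbenzofuran followed by stepwise, regiochemically fragile prenylation and chromenylation of a moracin‑type resorcinol.
2. Key idea (hidden symmetry): both C5 units are installed at once by a double aromatic Claisen rearrangement of the bis(1,1‑dimethylallyl) ether of 5‑bromoresorcinol. The meta‑Br and meta‑OR effects steer both migrations to the carbons flanking Br and leave the C–H between the oxygens untouched.
3. The C2v‑symmetric 5‑bromo‑4,6‑diprenylresorcinol is desymmetrised by one DDQ dehydrogenative cyclisation; either OH/prenyl pair gives the same 2H‑chromene.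
4. The hindered aryl bromide is joined to C2 of a 6‑silyloxybenzofuran by Negishi coupling, and fluoride desilylation gives the target.
5. Ring order: central arene and benzofuran are bought intact; the pyran ring is formed in step 4; the biaryl bond is made last.

Assumption: the target SMILES contains no stereocentre, no E/Z‑isomeric alkene and no defined axis, so it is achiral and "single enantiomer" requires no stereocontrol.

**Route**

Step 1
Reactants: 1, 2‑methylbut‑3‑en‑2‑ol
Product: 2, tert‑butyl (2‑methylbut‑3‑en‑2‑yl) carbonate
Conditions: n‑BuLi (1.0 equiv), THF, 0 °C; then Boc2O, 0 °C → rt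
Reagents that add atoms: di‑tert‑butyl dicarbonate, CC(C)(C)OC(=O)OC(=O)OC(C)(C)C
Why: O‑acylation of the tertiary lithium alkoxide by Boc2O (carbonate formation) gives the allylic carbonate needed for Pd‑allyl chemistry; no stereocentre is formed.

Step 2
Reactants: 3, 5‑bromobenzene‑1,3‑diol (5‑bromoresorcinol); 2 (3 equiv)
Product: 4, 1‑bromo‑3,5‑bis[(2‑methylbut‑3‑en‑2‑yl)oxy]benzene
Conditions: Pd(PPh3)4 (5 mol %), THF, 0 °C, quench at full conversion
Reagents that add atoms: none (both C5 units come from reactant 2)
Why: Tsuji–Trost decarboxylative O‑allylation, in which the tert‑butoxide released deprotonates the phenol and the phenoxide attacks the more substituted terminus of the 1,1‑dimethyl‑π‑allyl‑Pd under kinetic control to give the tertiary ether, while the electron‑rich ArBr does not undergo oxidative addition to Pd(PPh3)4 at 0 °C.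

Step 3
Reactants: 4
Product: 5, 5‑bromo‑4,6‑bis(3‑methylbut‑2‑en‑1‑yl)benzene‑1,3‑diol
Conditions: PhNEt2, 150 °C, Ar, 2–4 h
Reagents that add atoms: none
Why: Double aromatic Claisen ([3,3]‑sigmatropic) rearrangement, in which each tertiary allyl ether delivers a linear prenyl group through its CH2 terminus and the known meta‑substituent bias (electron‑withdrawing Br directs toward itself, donor OR directs para to itself) sends both migrations to the carbons flanking Br rather than to the carbon between the oxygens; the amine solvent suppresses acid‑catalysed chroman formation and no stereocentre is created.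

Step 4
Reactants: 5
Product: 6, 5‑bromo‑2,2‑dimethyl‑6‑(3‑methylbut‑2‑en‑1‑yl)‑2H‑chromen‑7‑ol
Conditions: DDQ (0.9 equiv, portionwise), toluene, rt; chromatography, recovered 5 recycled
Reagents that add atoms: none
Why: DDQ dehydrogenative cyclisation of an o‑prenylphenol (benzylic hydride abstraction to an o‑quinone methide, then oxa‑6π electrocyclisation) forms the 2,2‑dimethyl‑2H‑chromene; because 5 is C2v‑symmetric either OH/prenyl pair gives the same product, so the only selectivity issue is mono versus bis cyclisation, handled with sub‑stoichiometric oxidant and easy separation of diol, mono‑ol and bis‑ether.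

Step 5
Reactants: 7, 1‑benzofuran‑6‑ol
Product: 8, (1‑benzofuran‑6‑yloxy)tri(propan‑2‑yl)silane
Conditions: TIPSCl, imidazole, DMF, rt
Reagents that add atoms: triisopropylsilyl chloride, CC(C)[Si](Cl)(C(C)C)C(C)C
Why: Standard phenol silylation; the TIPS ether tolerates n‑BuLi at −78 °C and is removed at the end by fluoride without acid.

Step 6
Reactants: 8 (1.6 equiv); 6
Product: 9, 2,2‑dimethyl‑6‑(3‑methylbut‑2‑en‑1‑yl)‑5‑{6‑[(triisopropylsilyl)oxy]‑1‑benzofuran‑2‑yl}‑2H‑chromen‑7‑ol
Conditions: 8, n‑BuLi, THF, −78 °C; ZnCl2, −78 °C → rt; then 6 (pre‑treated with NaH, THF, 0 °C), Pd2(dba)3 (2.5 mol %), XPhos (10 mol %), THF, 60 °C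
Reagents that add atoms: none
Why: Negishi cross‑coupling, in which C2‑lithiation of the benzofuran and transmetalation to zinc give a 2‑heteroarylzinc that is not prone to protodemetalation, a bulky biarylphosphine‑Pd catalyst couples the di‑ortho‑substituted bromide, and the phenol is masked in situ as its phenoxide (meta to C–Br, so oxidative addition is not retarded) with no allylic leaving group present to divert Pd.

Step 7
Reactants: 9
Product: 10, cathafuran C, 5‑(6‑hydroxy‑1‑benzofuran‑2‑yl)‑2,2‑dimethyl‑6‑(3‑methylbut‑2‑en‑1‑yl)‑2H‑chromen‑7‑ol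
Conditions: TBAF, THF, 0 °C; aq NH4Cl
Reagents that add atoms: none
Why: Fluoride‑mediated Si–O cleavage of the aryl TIPS ether under non‑acidic conditions, which leaves the acid‑sensitive o‑prenylphenol and the 2H‑chromene untouched.

**Compound list**

1 | 2‑methylbut‑3‑en‑2‑ol | CC(C)(O)C=C | starting material
2 | tert‑butyl (2‑methylbut‑3‑en‑2‑yl) carbonate | C=CC(C)(C)OC(=O)OC(C)(C)C | intermediate
3 | 5‑bromobenzene‑1,3‑diol | Oc1cc(O)cc(Br)c1 | starting material
4 | 1‑bromo‑3,5‑bis[(2‑methylbut‑3‑en‑2‑yl)oxy]benzene | C=CC(C)(C)Oc1cc(Br)cc(OC(C)(C)C=C)c1 | intermediate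
5 | 5‑bromo‑4,6‑bis(3‑methylbut‑2‑en‑1‑yl)benzene‑1,3‑diol | CC(C)=CCc1c(O)cc(O)c(CC=C(C)C)c1Br | intermediate
6 | 5‑bromo‑2,2‑dimethyl‑6‑(3‑methylbut‑2‑en‑1‑yl)‑2H‑chromen‑7‑ol | CC(C)=CCc1c(O)cc2c(c1Br)C=CC(C)(C)O2 | intermediate
7 | 1‑benzofuran‑6‑ol | Oc1ccc2ccoc2c1 | starting material
8 | (1‑benzofuran‑6‑yloxy)tri(propan‑2‑yl)silane | CC(C)[Si](Oc1ccc2ccoc2c1)(C(C)C)C(C)C | intermediate
9 | 2,2‑dimethyl‑6‑prenyl‑5‑{6‑[(triisopropylsilyl)oxy]‑1‑benzofuran‑2‑yl}‑2H‑chromen‑7‑ol | CC(C)=CCc1c(O)cc2c(c1-c1cc3ccc(O[Si](C(C)C)(C(C)C)C(C)C)cc3o1)C=CC(C)(C)O2 | intermediate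
10 | cathafuran C | CC(C)=CCc1c(O)cc2c(c1-c1cc3ccc(O)cc3o1)C=CC(C)(C)O2 | target

**Totals**

Total step count: 7.
Longest linear sequence: 6 steps (1 → 2 → 4 → 5 → 6 → 9 → 10); 5 steps from 5‑bromoresorcinol.

**Three steps most likely to fail**

1. Step 4 (desymmetrising DDQ monocyclisation). The two sites are expected to react at similar rates, so mono‑chromene should not exceed roughly 40–50 % per pass, with bis‑chromene as by‑product. Fallback: drop the symmetric intermediate and differentiate the oxygens by construction. Convert 3‑bromophenol to its 1,1‑dimethylpropargyl ether and run the thermal propargyl Claisen/oxa‑6π sequence to 5‑bromo‑2,2‑dimethyl‑2H‑chromene. Install the 7‑OH by Ir‑catalysed C–H borylation/oxidation at the only C–H meta to both substituents. Then one reverse‑prenyl etherification and a single Claisen to C6 gives 6 without a statistical step.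

2. Step 3 (double Claisen). Risks are partial migration to the carbon between the oxygens and loss of isoprene from the tertiary ethers. Fallback: place the prenyls by halogen‑directed chemistry. Dibrominate methyl 3,5‑bis(methoxymethoxy)benzoate with NBS (para to each OMOM, giving the 2,6‑dibromide), then run a double Stille prenylation with tributyl(prenyl)stannane. The ester then becomes benzofuran C2 by O‑acylation and intramolecular Wittig reaction with a (2‑hydroxy‑4‑silyloxybenzyl)triphenylphosphonium salt, followed by deprotection and the same DDQ step.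

3. Step 6 (Negishi coupling at a di‑ortho‑substituted bromide bearing a phenoxide). Fallback: move the metal‑catalysed bond formation away from the congested carbon and build the furan ring instead. Protect the 7‑OH of 6, carry out Br–Li exchange and DMF formylation, and homologate the aldehyde to the terminal alkyne (Ohira–Bestmann). Then couple the unhindered alkyne terminus with 2‑iodo‑5‑(silyloxy)phenol and close the benzofuran by 5‑endo‑dig cyclisation, followed by desilylation.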